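**Retrosynthetic overview**
1. The veratrate is cut back to the 3a,5-diol 14. The C5 oxygen comes from allylic oxidation and hydroxyl-directed reduction of the carotane-type alcohol 11, and the isopropyl group from an isopropenyl group.
2. Key disconnection C3–C3a: the tertiary ring-fusion alcohol C3a–OH with a cis isopropenyl group on the neighbouring C3 of the cyclopentane is the homoallylic-alcohol retron of a type-I carbonyl-ene reaction. The enophile is a C3a ketone in the seven-membered ring, and its quaternary neighbour C8a carries the CH3 and a homoprenyl chain.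
3. That ketone is a cyclohept-4-enone (C3a carbonyl, α-quaternary C8a, γ,δ-alkene C6=C7), which is the Claisen ring-expansion product of a 2-vinyl-5-alkylidenetetrahydrofuran. Both events are run in one flask, and the configuration of C8a is relayed from the carbinol carbon of (R)-linalool.
4. The (Z)-enol ether 8 is built from (R)-(−)-linalool by ozonolysis, alkyne homologation, acetylide alkylation, anti-iodoetherification and Negishi methylation.
5. Ring order: temporary tetrahydrofuran (step 4, destroyed again in step 6), then the seven-membered carbocycle (Claisen, step 6), then the five-membered ring last (ene, step 6).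

Key step: step 6

Assumption: the target is read as the (3R,3aS,5R,8aR) isomer (3a-OH, 8a-CH3 and 3-isopropyl mutually cis on the cyclopentane, 5-acyloxy trans to 3a-OH; azulene numbering for all bicyclic compounds), and commercial (R)-(−)-linalool of high enantiomeric purity is taken as the only source of absolute configuration.

**Route**

Step 1
Reactants: 1 (R)-(−)-linalool
Product: 2 (5R)-5-methyl-5-vinyltetrahydrofuran-2-ol (lactol; anomer mixture)
Conditions: O3 (1.0 equiv, Sudan Red 7B end-point), CH2Cl2/MeOH, NaHCO3, −78 °C; then Me2S, −78 °C → rt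
Reagents that add atoms: ozone, [O-][O+]=O
Why: Ozonolysis is electrophilic and should cleave the electron-rich trisubstituted 6,7-alkene well before the monosubstituted vinyl group, which is deactivated by the adjacent C–O bond; the γ-hydroxy aldehyde closes to the lactol without touching the carbinol stereocentre.

Step 2
Reactants: 2 (5R)-5-methyl-5-vinyltetrahydrofuran-2-ol
Product: 4 (R)-3-methylhept-1-en-6-yn-3-ol, via hydroxy aldehyde 3 (not isolated)
Conditions: dimethyl (1-diazo-2-oxopropyl)phosphonate, K2CO3, MeOH, 0 °C → rt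
Reagents that add atoms: dimethyl (1-diazo-2-oxopropyl)phosphonate (Ohira–Bestmann reagent), CC(=O)C(=[N+]=[N-])P(=O)(OC)OC
Why: Seyferth–Gilbert homologation with the Ohira–Bestmann reagent acts on the open hydroxy-aldehyde tautomer of the lactol under mild K2CO3/MeOH conditions and turns CHO into a terminal alkyne with the stereocentre untouched.

Step 3
Reactants: 4 (R)-3-methylhept-1-en-6-yn-3-ol; 5 5-bromo-2-methylpent-2-ene
Product: 6 (R)-3,11-dimethyldodeca-1,10-dien-6-yn-3-ol
Conditions: n-BuLi (2.1 equiv), THF, −78 → 0 °C; then 5, DMPU, 0 °C → rt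
Reagents that add atoms: none
Why: In the O,C-dilithio species the acetylide carbon is by far the better nucleophile than the hindered tertiary alkoxide, so SN2 alkylation with the primary bromide should occur at carbon only (acetylide alkylation).

Step 4
Reactants: 6 (R)-3,11-dimethyldodeca-1,10-dien-6-yn-3-ol
Product: 7 (2E,5R)-2-(1-iodo-5-methylhex-4-en-1-ylidene)-5-methyl-5-vinyltetrahydrofuran
Conditions: I2 (1.05 equiv), NaHCO3, MeCN, 0 °C, dark; basic work-up, no acidic chromatography
Reagents that add atoms: iodine, II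
Why: Iodonium activation of the alkyne and anti attack of the tertiary hydroxyl in a 5-exo-dig iodoetherification place oxygen and iodine trans, which fixes the (E) geometry of the tetrasubstituted enol ether; iodonium formation at the two alkenes is reversible and has no internal nucleophile to trap it.

Step 5
Reactants: 7 (2E,5R)-2-(1-iodo-5-methylhex-4-en-1-ylidene)-5-methyl-5-vinyltetrahydrofuran
Product: 8 (2Z,5R)-5-methyl-2-(6-methylhept-5-en-2-ylidene)-5-vinyltetrahydrofuran
Conditions: MeZnCl (1.5 equiv), Pd(PPh3)4 (5 mol %), THF, 0 °C → rt; Et3N-buffered work-up, basic alumina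
Reagents that add atoms: methylzinc chloride, C[Zn]Cl
Why: Negishi cross-coupling of the alkenyl iodide proceeds with retention of alkene geometry under neutral conditions that the acid-sensitive enol ether tolerates, and gives the (Z)-enol ether in which the homoprenyl chain is cis to the ring oxygen.

Step 6
Reactants: 8 (2Z,5R)-5-methyl-2-(6-methylhept-5-en-2-ylidene)-5-vinyltetrahydrofuran
Product: 10 (3R,3aS,8aR)-6,8a-dimethyl-3-(prop-1-en-2-yl)-2,3,4,5,8,8a-hexahydroazulen-3a(1H)-ol, via cycloheptenone 9 (not isolated)
Conditions: PhMe, 185 °C, sealed base-washed tube, 4 h; then −78 °C, CH2Cl2, Me2AlCl (2 equiv), → −20 °C; aq. Rochelle salt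
Reagents that add atoms: none
Why: Heating triggers a concerted [3,3]-sigmatropic (Claisen) ring expansion of the allyl vinyl ether C=C–O–C–C=C embedded in 8 to the cyclohept-4-enone 9, and Me2AlCl then activates the ketone of 9 for a type-I intramolecular carbonyl-ene reaction in which the less substituted carbon of the side-chain alkene bonds to the carbonyl carbon while an allylic methyl hydrogen passes to oxygen. The closest known reactions are the thermal Claisen ring expansion of 2-methyl-2-vinyl-5-isopropylidenetetrahydrofuran to 2,2,5-trimethylcyclohept-4-enone and the Lewis-acid carbonyl-ene cyclisation of citronellal-type olefinic carbonyl compounds; tandem Claisen–ene sequences are established. The seven-membered ring closes first, by ring expansion through a boat-like bicyclic six-centre transition state in which the temporary C–O tether is cut, and the five-membered ring closes last in a 5-exo (3,4)-ene mode with Markovnikov polarity. C8a is set by suprafacial chirality transfer, because the vinyl group can reach the exocyclic enol-ether carbon only on its own face of the tetrahydrofuran, so the (5R) centre and the (Z) geometry translate into (R)-9; C3a follows because the three-carbon tether on C8a can reach only the adjacent carbonyl face, which leaves the new hydroxyl cis to the C8a methyl (cis ring fusion); C3 follows from the six-membered hydrogen-transfer array, which needs the carbonyl oxygen and the isopropylidene methyl syn and so places isopropenyl cis to the hydroxyl. The step needs the side-chain alkene to react in preference to the ring alkene and proton transfer to beat chloride capture: the ring alkene could only close a four-membered ring across the cycloheptenone, and Me2AlCl acts as Lewis acid and proton scavenger, so the alkoxide forms irreversibly with loss of methane.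

Step 7
Reactants: 10 (3R,3aS,8aR)-6,8a-dimethyl-3-(prop-1-en-2-yl)-2,3,4,5,8,8a-hexahydroazulen-3a(1H)-ol
Product: 11 (3R,3aS,8aR)-3-isopropyl-6,8a-dimethyl-2,3,4,5,8,8a-hexahydroazulen-3a(1H)-ol
Conditions: H2 (1 atm), RhCl(PPh3)3 (5 mol %), benzene, rt
Reagents that add atoms: none
Why: RhCl(PPh3)3-catalysed homogeneous hydrogenation reduces the 1,1-disubstituted isopropenyl group much faster than the trisubstituted ring alkene, and no stereocentre is formed or touched.

Step 8
Reactants: 11 (3R,3aS,8aR)-3-isopropyl-6,8a-dimethyl-2,3,4,5,8,8a-hexahydroazulen-3a(1H)-ol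
Product: 13 (3R,3aS,8aR)-3a-hydroxy-3-isopropyl-6,8a-dimethyl-2,3,3a,4,8,8a-hexahydroazulen-5(1H)-one, via allylic alcohol 12 (not isolated)
Conditions: SeO2 (0.3 equiv), t-BuOOH (2 equiv), CH2Cl2, 0 °C → rt; then activated MnO2 (excess), rt
Reagents that add atoms: selenium dioxide, O=[Se]=O; tert-butyl hydroperoxide, CC(C)(C)OO
Why: Allylic oxidation with SeO2 (ene reaction, then [2,3]-sigmatropic shift) should attack the ring CH2 on the more substituted end of the trisubstituted alkene (C5), as 1-methylcycloalkenes give 2-methylcycloalk-2-en-1-ols, and MnO2 then oxidises both C5 epimers of the secondary allylic alcohol to the same enone, so the facial course of the hydroxylation does not matter.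

Step 9
Reactants: 13 (3R,3aS,8aR)-3a-hydroxy-3-isopropyl-6,8a-dimethyl-2,3,3a,4,8,8a-hexahydroazulen-5(1H)-one
Product: 14 (3R,3aS,5R,8aR)-3-isopropyl-6,8a-dimethyl-2,3,4,5,8,8a-hexahydroazulene-3a,5(1H)-diol
Conditions: Me4NBH(OAc)3 (5 equiv), MeCN/AcOH (1:1), −30 → −20 °C
Reagents that add atoms: none
Why: Evans–Saksena reduction: the tertiary 3a-hydroxyl exchanges onto boron and delivers hydride intramolecularly to the same face of the C5 carbonyl, which should set C5 as the trans (anti) 1,3-diol (5R) by 1,2-reduction of the enone.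

Step 10
Reactants: 14 (3R,3aS,5R,8aR)-3-isopropyl-6,8a-dimethyl-2,3,4,5,8,8a-hexahydroazulene-3a,5(1H)-diol; 15 3,4-dimethoxybenzoyl chloride
Product: 16 (3R,3aS,5R,8aR)-3a-hydroxy-3-isopropyl-6,8a-dimethyl-1,2,3,3a,4,5,8,8a-octahydroazulen-5-yl 3,4-dimethoxybenzoate (target)
Conditions: Et3N, DMAP (cat.), CH2Cl2, 0 °C → rt
Reagents that add atoms: none
Why: DMAP-catalysed acylation with the acid chloride (nucleophilic catalysis) should occur only at the secondary allylic hydroxyl, because the tertiary ring-fusion hydroxyl is too hindered, and esterification with retention at C5 gives the target.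

**Compound list**
1 | (R)-(−)-linalool | CC(C)=CCC[C@@](C)(O)C=C | starting material
2 | (5R)-5-methyl-5-vinyltetrahydrofuran-2-ol (anomer mixture) | OC1CC[C@@](C)(O1)C=C | intermediate
3 | (R)-4-hydroxy-4-methylhex-5-enal (open form of 2) | O=CCC[C@@](C)(O)C=C | intermediate
4 | (R)-3-methylhept-1-en-6-yn-3-ol | C#CCC[C@@](C)(O)C=C | intermediate
5 | 5-bromo-2-methylpent-2-ene | CC(C)=CCCBr | starting material
6 | (R)-3,11-dimethyldodeca-1,10-dien-6-yn-3-ol | CC(C)=CCCC#CCC[C@@](C)(O)C=C | intermediate
7 | (2E,5R)-2-(1-iodo-5-methylhex-4-en-1-ylidene)-5-methyl-5-vinyltetrahydrofuran | CC(C)=CCC/C(I)=C1/CC[C@](C)(C=C)O1 | intermediate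
8 | (2Z,5R)-5-methyl-2-(6-methylhept-5-en-2-ylidene)-5-vinyltetrahydrofuran | CC(C)=CCC/C(C)=C1/CC[C@](C)(C=C)O1 | intermediate
9 | (R)-2,5-dimethyl-2-(4-methylpent-3-en-1-yl)cyclohept-4-en-1-one | O=C1CCC(C)=CC[C@@]1(C)CCC=C(C)C | intermediate
10 | (3R,3aS,8aR)-6,8a-dimethyl-3-(prop-1-en-2-yl)-2,3,4,5,8,8a-hexahydroazulen-3a(1H)-ol | C1C[C@]2(O)[C@@H](C(C)=C)CC[C@]2(C)CC=C1C | intermediate
11 | (3R,3aS,8aR)-3-isopropyl-6,8a-dimethyl-2,3,4,5,8,8a-hexahydroazulen-3a(1H)-ol | C1C[C@]2(O)[C@@H](C(C)C)CC[C@]2(C)CC=C1C | intermediate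
12 | (3R,3aS,8aR)-3-isopropyl-6,8a-dimethyl-2,3,4,5,8,8a-hexahydroazulene-3a,5(1H)-diol, C5 epimer mixture | OC1C[C@]2(O)[C@@H](C(C)C)CC[C@]2(C)CC=C1C | intermediate
13 | (3R,3aS,8aR)-3a-hydroxy-3-isopropyl-6,8a-dimethyl-2,3,3a,4,8,8a-hexahydroazulen-5(1H)-one | O=C1C[C@]2(O)[C@@H](C(C)C)CC[C@]2(C)CC=C1C | intermediate
14 | (3R,3aS,5R,8aR)-3-isopropyl-6,8a-dimethyl-2,3,4,5,8,8a-hexahydroazulene-3a,5(1H)-diol | O[C@@H]1C[C@]2(O)[C@@H](C(C)C)CC[C@]2(C)CC=C1C | intermediate
15 | 3,4-dimethoxybenzoyl chloride | COc1ccc(C(=O)Cl)cc1OC | starting material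
16 | (3R,3aS,5R,8aR)-3a-hydroxy-3-isopropyl-6,8a-dimethyl-1,2,3,3a,4,5,8,8a-octahydroazulen-5-yl 3,4-dimethoxybenzoate | COc1ccc(C(=O)O[C@@H]2C[C@]3(O)[C@@H](C(C)C)CC[C@]3(C)CC=C2C)cc1OC | target

**Step count**
Total steps: 10. Longest linear sequence: 10 steps (1 → 16).

**Steps most likely to fail, with fallbacks**

Step 6. The ene closure on the hindered α-quaternary ketone may be slow or may run through an open cation. That would lead to chloride capture, loss of the wrong proton or interception of the tertiary cation by the ring alkene, and would erode the cis C3/C3a relationship. The fallback sets out from ketone 9, isolated after the thermal stage on Et3N-deactivated silica. The cyclisation is run deliberately as a stepwise Prins reaction with TiCl4 (1.1 equiv, CH2Cl2, −78 °C), in which the chloride of the titanium alkoxide collapses onto the tertiary cation held next to oxygen. This should give the chlorohydrin (3S,3aS,8aR)-3-(2-chloropropan-2-yl)-6,8a-dimethyl-2,3,4,5,8,8a-hexahydroazulen-3a(1H)-ol F1 (the changed C3 descriptor reflects only the priority of the chlorinated group). Radical dechlorination (Bu3SnH, AIBN, benzene, 80 °C) then gives the isopropyl compound directly, so the route is rejoined at 11 and step 7 is skipped.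

Step 8. The allylic oxidation may go to the wrong site (the C6 methyl or C8), may over-oxidise, or the acidic selenium species may dehydrate or etherify the tertiary alcohol. The fallback sets out from 11 and moves the oxygen into place by classical carbonyl transposition.
- Hydroboration–oxidation (BH3·THF; NaOH, H2O2) puts oxygen on C7, the only CH of the alkene, to give (3R,3aS,8aR)-3-isopropyl-6,8a-dimethyldecahydroazulene-3a,7-diol F2; its new centres at C6 and C7 are erased later.
- Dess–Martin oxidation of the secondary alcohol gives the 7-ketone (3R,3aS,8aR)-3a-hydroxy-3-isopropyl-6,8a-dimethyloctahydroazulen-7(1H)-one F3.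
- Dehydrogenation with IBX (DMSO, 70 °C) can only occur towards C6/C5, because C8 is flanked by the quaternary C8a, and gives the transposed enone (3R,3aS,8aR)-3a-hydroxy-3-isopropyl-6,8a-dimethyl-2,3,3a,4,8,8a-hexahydroazulen-7(1H)-one F4.
- Weitz–Scheffer epoxidation (H2O2, NaOH, MeOH) gives (3R,3aS,8aR)-5,6-epoxy-3a-hydroxy-3-isopropyl-6,8a-dimethyloctahydroazulen-7(1H)-one F5.
- Wharton transposition (N2H4·H2O, cat. AcOH, MeOH) returns the C6=C7 alkene with the hydroxyl now on C5. This is compound 12, which is oxidised with MnO2 as in step 8, so the route is rejoined at 13.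

Step 4. Iodine may attack the trisubstituted chain alkene or the electron-rich product, and the α-iodo enol ether may hydrolyse. The fallback sets out from 4 and builds the prenyl terminus only after the halocyclisation.
- Alkylation of the dianion of 4 with (3-bromopropoxy)(tert-butyl)dimethylsilane (n-BuLi, THF/DMPU) gives (R)-10-[(tert-butyldimethylsilyl)oxy]-3-methyldec-1-en-6-yn-3-ol F6.
- Iodoetherification as in step 4, now without a nucleophilic alkene, gives (2E,5R)-2-[4-(tert-butyldimethylsilyloxy)-1-iodobutylidene]-5-methyl-5-vinyltetrahydrofuran F7.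
- Negishi methylation as in step 5 gives (2Z,5R)-2-[5-(tert-butyldimethylsilyloxy)pentan-2-ylidene]-5-methyl-5-vinyltetrahydrofuran F8.
- TBAF (THF) gives (Z)-4-[(5R)-5-methyl-5-vinyldihydrofuran-2(3H)-ylidene]pentan-1-ol F9.
- Parikh–Doering oxidation (SO3·pyridine, DMSO, i-Pr2NEt) gives (Z)-4-[(5R)-5-methyl-5-vinyldihydrofuran-2(3H)-ylidene]pentanal F10.
- Wittig olefination with isopropylidenetriphenylphosphorane (from isopropyltriphenylphosphonium iodide and n-BuLi, THF) installs the CH=C(CH3)2 terminus, so the route is rejoined at 8.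

**Further compounds**
F1 | step 6 | (3S,3aS,8aR)-3-(2-chloropropan-2-yl)-6,8a-dimethyl-2,3,4,5,8,8a-hexahydroazulen-3a(1H)-ol | C1C[C@]2(O)[C@@H](C(C)(C)Cl)CC[C@]2(C)CC=C1C
F2 | step 8 | (3R,3aS,8aR)-3-isopropyl-6,8a-dimethyldecahydroazulene-3a,7-diol (C6/C7 epimers) | C1C[C@]2(O)[C@@H](C(C)C)CC[C@]2(C)CC(O)C1C
F3 | step 8 | (3R,3aS,8aR)-3a-hydroxy-3-isopropyl-6,8a-dimethyloctahydroazulen-7(1H)-one (C6 epimers) | C1C[C@]2(O)[C@@H](C(C)C)CC[C@]2(C)CC(=O)C1C
F4 | step 8 | (3R,3aS,8aR)-3a-hydroxy-3-isopropyl-6,8a-dimethyl-2,3,3a,4,8,8a-hexahydroazulen-7(1H)-one | C=1C[C@]2(O)[C@@H](C(C)C)CC[C@]2(C)CC(=O)C=1C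
F5 | step 8 | (3R,3aS,8aR)-5,6-epoxy-3a-hydroxy-3-isopropyl-6,8a-dimethyloctahydroazulen-7(1H)-one | C12C[C@]3(O)[C@@H](C(C)C)CC[C@]3(C)CC(=O)C1(C)O2
F6 | step 4 | (R)-10-[(tert-butyldimethylsilyl)oxy]-3-methyldec-1-en-6-yn-3-ol | CC(C)(C)[Si](C)(C)OCCCC#CCC[C@@](C)(O)C=C
F7 | step 4 | (2E,5R)-2-[4-(tert-butyldimethylsilyloxy)-1-iodobutylidene]-5-methyl-5-vinyltetrahydrofuran | CC(C)(C)[Si](C)(C)OCCC/C(I)=C1/CC[C@](C)(C=C)O1
F8 | step 4 | (2Z,5R)-2-[5-(tert-butyldimethylsilyloxy)pentan-2-ylidene]-5-methyl-5-vinyltetrahydrofuran | CC(C)(C)[Si](C)(C)OCCC/C(C)=C1/CC[C@](C)(C=C)O1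
F9 | step 4 | (Z)-4-[(5R)-5-methyl-5-vinyldihydrofuran-2(3H)-ylidene]pentan-1-ol | OCCC/C(C)=C1/CC[C@](C)(C=C)O1
F10 | step 4 | (Z)-4-[(5R)-5-methyl-5-vinyldihydrofuran-2(3H)-ylidene]pentanal | O=CCC/C(C)=C1/CC[C@](C)(C=C)O1
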